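**Retrosynthetic overview**

- The strategy rests on one repeated feature. Each of the six rings has one oxygen-bearing carbon flanked by two hydroxyls: C1 of ring A (ether to ring B), C4 of rings B to E (ether to the next ring) and C4 of ring F (free OH). The twelve flanking hydroxyls (C2/C6 of ring A, C3/C5 of rings B to F) stand where formyl groups would activate a fluoride on the flanked carbon for SNAr.
- Endgame: BBr3 cleaves the ring F methyl ether and the ring A tert-butyl ether, after methanolysis of twelve aryl formates that come from a twelvefold Baeyer-Villiger oxidation of hexameric dodecaaldehyde 22.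
- 22 is grown from ring F to ring A by five SNAr couplings. In each, the unhindered phenoxide of the chain attacks the C-F carbon of one monomer, 5-tert-butoxy-2-fluoroisophthalaldehyde 11, and TFA then frees the para oxygen for the next round.
- Monomer 11 comes from 4-fluorophenol by O-tert-butylation and two fluorine-directed lithiation/DMF formylations. The ring F unit 13 comes from 11 by methoxide SNAr and TFA.
- No ring is formed. All six benzene rings derive from 4-fluorophenol and are joined in the order F, E, D, C, B, A.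

Key step: step 16

Remark on the chemistry: the ring A end cap is carried as a tert-butyl ether instead of a methyl ether, so that the single monomer 11 serves all six rings; the final BBr3 step removes it together with the ring F methyl ether.

Naming convention for the oligomers: every ring is an isophthalaldehyde unit (formyl groups at C1 and C3). Its C2 carries the ether oxygen bound to C5 of the next ring toward ring F. Ring F carries OMe at C2, and the first ring of the chain carries O-tert-butyl or OH at C5.

**Route**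

Step 1
Reactants: 1 4-fluorophenol
Product: 2 1-tert-butoxy-4-fluorobenzene
Conditions: isobutene (excess), TfOH (cat.), CH2Cl2, −78 °C
Reagents that add atoms: isobutene, CC(C)=C
Why: Acid-catalysed addition of the phenol O-H across isobutene (capture of the tert-butyl cation) should give the aryl tert-butyl ether at low temperature before Friedel-Crafts C-alkylation can compete.

Step 2
Reactants: 2 1-tert-butoxy-4-fluorobenzene; 3 N,N-dimethylformamide
Product: 6 5-tert-butoxy-2-fluorobenzaldehyde, via (5-tert-butoxy-2-fluorophenyl)lithium 4 (not isolated), via lithium hemiaminal alkoxide 5 (not isolated)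
Conditions: n-BuLi, PMDTA, THF, −78 °C; DMF, −78 to 0 °C; 1 M HCl, 0 °C
Reagents that add atoms: none
Why: Fluorine-directed ortho-lithiation followed by formylation with DMF: with lithium saturated by PMDTA the base should remove the most acidic ring proton, next to fluorine, while the bulky, weakly coordinating tert-butoxy group does not direct.

Step 3
Reactants: 6 5-tert-butoxy-2-fluorobenzaldehyde
Product: 7 4-tert-butoxy-2-(dimethoxymethyl)-1-fluorobenzene
Conditions: HC(OMe)3, PPTS (cat.), MeOH, 40 °C
Reagents that add atoms: trimethyl orthoformate, COC(OC)OC; methanol, CO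
Why: Acid-catalysed acetalisation with the orthoformate as water scavenger masks the aldehyde against the organolithium of the next step, and PPTS is too weak an acid to cleave the aryl tert-butyl ether.

Step 4
Reactants: 7 4-tert-butoxy-2-(dimethoxymethyl)-1-fluorobenzene; 3 N,N-dimethylformamide
Product: 11 5-tert-butoxy-2-fluoroisophthalaldehyde, via aryllithium 8 (not isolated), via lithium hemiaminal alkoxide 9 (not isolated), via acetal aldehyde 10 (not isolated)
Conditions: n-BuLi, PMDTA, THF, −78 °C; DMF, −78 to 0 °C; then 1 M HCl, THF, rt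
Reagents that add atoms: none
Why: A second fluorine-directed ortho-lithiation should take the remaining proton next to fluorine (the proton between the acetal and the tert-butoxy group is hindered and less acidic), DMF formylates the aryllithium, and dilute aqueous acid hydrolyses the dimethyl acetal while the aryl tert-butyl ether survives.

Step 5
Reactants: 11 5-tert-butoxy-2-fluoroisophthalaldehyde
Product: 12 5-tert-butoxy-2-methoxyisophthalaldehyde
Conditions: NaOMe, MeOH, 0 °C to rt
Reagents that add atoms: sodium methoxide, C[O-].[Na+]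
Why: Nucleophilic aromatic substitution: methoxide adds at the C-F carbon, whose Meisenheimer intermediate is stabilised by both ortho formyl groups, and fluoride leaves.

Step 6
Reactants: 12 5-tert-butoxy-2-methoxyisophthalaldehyde
Product: 13 5-hydroxy-2-methoxyisophthalaldehyde
Conditions: TFA, CH2Cl2, 0 °C to rt
Reagents that add atoms: none
Why: Acidolysis of the aryl tert-butyl ether (loss of the tert-butyl cation as isobutene) should free the phenol, while the aldehydes and the methyl ether are inert to TFA and the electron-poor ring is not C-alkylated.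

Step 7
Reactants: 13 5-hydroxy-2-methoxyisophthalaldehyde; 11 5-tert-butoxy-2-fluoroisophthalaldehyde
Product: 14 5-tert-butoxy-2-(3,5-diformyl-4-methoxyphenoxy)isophthalaldehyde (dimer E-F)
Conditions: K2CO3, DMF, rt to 40 °C
Reagents that add atoms: none
Why: Uncatalysed SNAr forms the E-F ether: the unhindered phenoxide of 13 attacks the fluoride-bearing carbon of 11 between its two formyl groups, and the tert-butyl ether is stable to carbonate and fluoride.

Step 8
Reactants: 14 dimer E-F tert-butyl ether
Product: 15 2-(3,5-diformyl-4-methoxyphenoxy)-5-hydroxyisophthalaldehyde (dimer phenol)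
Conditions: TFA, CH2Cl2, 0 °C to rt
Reagents that add atoms: none
Why: Acidolysis of the aryl tert-butyl ether frees the ring E oxygen para to the new ether, and diaryl ether, methyl ether and aldehydes are stable to TFA.

Step 9
Reactants: 15 dimer phenol; 11 5-tert-butoxy-2-fluoroisophthalaldehyde
Product: 16 trimer D-E-F hexaaldehyde, tert-butyl ether at C5 of ring D
Conditions: K2CO3, DMF, rt to 40 °C
Reagents that add atoms: none
Why: SNAr forms the D-E ether: fluoride between two formyl groups is displaced much faster than the aryloxide or methoxide of the ethers already present, so the chain should grow by one ring without exchange.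

Step 10
Reactants: 16 trimer tert-butyl ether
Product: 17 trimer D-E-F hexaaldehyde, free OH at C5 of ring D
Conditions: TFA, CH2Cl2, 0 °C to rt
Reagents that add atoms: none
Why: The same tert-butyl ether acidolysis as in step 8; nothing else in the molecule is acid-labile.

Step 11
Reactants: 17 trimer phenol; 11 5-tert-butoxy-2-fluoroisophthalaldehyde
Product: 18 tetramer C-D-E-F octaaldehyde, tert-butyl ether at C5 of ring C
Conditions: K2CO3, DMF, rt to 40 °C
Reagents that add atoms: none
Why: SNAr forms the C-D ether by attack of the terminal phenoxide, which lies meta to its own formyl groups and is not hydrogen-bonded, on the doubly activated C-F carbon of 11.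

Step 12
Reactants: 18 tetramer tert-butyl ether
Product: 19 tetramer C-D-E-F octaaldehyde, free OH at C5 of ring C
Conditions: TFA, CH2Cl2, 0 °C to rt
Reagents that add atoms: none
Why: The same tert-butyl ether acidolysis; the electron-poor rings do not trap the tert-butyl cation.

Step 13
Reactants: 19 tetramer phenol; 11 5-tert-butoxy-2-fluoroisophthalaldehyde
Product: 20 pentamer B-C-D-E-F decaaldehyde, tert-butyl ether at C5 of ring B
Conditions: K2CO3, DMF, rt to 40 °C
Reagents that add atoms: none
Why: SNAr forms the B-C ether; a small excess of 11 and the lowest workable temperature should keep phenoxide attack on internal ethers negligible.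

Step 14
Reactants: 20 pentamer tert-butyl ether
Product: 21 pentamer B-C-D-E-F decaaldehyde, free OH at C5 of ring B
Conditions: TFA, CH2Cl2, 0 °C to rt
Reagents that add atoms: none
Why: The same tert-butyl ether acidolysis, giving the last chain phenol.

Step 15
Reactants: 21 pentamer phenol; 11 5-tert-butoxy-2-fluoroisophthalaldehyde
Product: 22 hexameric dodecaaldehyde (ring A 4-O-tert-butyl, ring F 4-O-methyl)
Conditions: K2CO3, DMF, rt to 40 °C
Reagents that add atoms: none
Why: The fifth SNAr forms the A-B ether and completes the chain; the tert-butyl group on ring A now serves as the end cap.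

Step 16
Reactants: 22 hexameric dodecaaldehyde
Product: 23 hexameric dodecaformate (ring A 4-O-tert-butyl, ring F 4-O-methyl)
Conditions: mCPBA (dried, about 30 equiv), CH2Cl2, 0 °C to reflux
Reagents that add atoms: 3-chloroperoxybenzoic acid (mCPBA), OOC(=O)c1cccc(Cl)c1
Why: Each formyl group adds the peracid to give a peroxyhemiacetal (Criegee intermediate), and the aryl carbon antiperiplanar to the O-O bond migrates to oxygen as 3-chlorobenzoate leaves, so every aryl-CHO bond becomes an aryl-O-CHO bond. The closest known reaction is the Baeyer-Villiger (Dakin-type) oxidation of 2-alkoxy- and 2-aryloxybenzaldehydes to aryl formates with mCPBA, applied here twelve times in one substrate. No ring is closed and no stereocentre is formed. The selectivity needed is aryl over hydride migration at all twelve sites, and what should secure it is that every formyl group stands ortho to an ether oxygen (the diaryl ether oxygen in rings A to E, the methoxy oxygen in ring F) whose lone pair stabilises the electron-poor migrating carbon. The second formyl group of a ring should not be slowed by the first oxidation, since formyloxy is no stronger a meta acceptor than formyl. The tert-butyl, methyl and diaryl ethers are inert to the peracid, and anhydrous conditions keep the formates from hydrolysing to phenols that excess oxidant could attack.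

Step 17
Reactants: 23 hexameric dodecaformate
Product: 24 hexameric dodecaphenol (ring A 4-O-tert-butyl, ring F 4-O-methyl)
Conditions: KHCO3 (cat.), degassed MeOH/THF, 0 °C to rt, Ar; acidic work-up
Reagents that add atoms: none
Why: Transesterification of the activated aryl formates to methyl formate should be fast under near-neutral conditions, and bicarbonate with exclusion of air keeps the electron-rich polyphenol from forming phenoxide that would autoxidise.

Step 18
Reactants: 24 hexameric dodecaphenol
Product: 25 CNP0187343.0 (target)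
Conditions: BBr3 (large excess), CH2Cl2, −78 °C to rt, Ar; then H2O, 0 °C
Reagents that add atoms: none
Why: Lewis-acid ether cleavage: BBr3 coordinates the two alkyl ether oxygens, bromide removes the methyl group by SN2 and the tert-butyl group leaves by ionisation, while the diaryl ether bonds (sp2 carbon on both sides) cannot be cleaved and the phenols are released from their borates on hydrolysis.

**Compound list**

1 | 4-fluorophenol | Oc1ccc(F)cc1 | starting material
2 | 1-tert-butoxy-4-fluorobenzene | CC(C)(C)Oc1ccc(F)cc1 | intermediate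
3 | N,N-dimethylformamide | CN(C)C=O | starting material
4 | (5-tert-butoxy-2-fluorophenyl)lithium | [Li]c1cc(OC(C)(C)C)ccc1F | intermediate
5 | lithium (5-tert-butoxy-2-fluorophenyl)(dimethylamino)methoxide | CN(C)C(O[Li])c1cc(OC(C)(C)C)ccc1F | intermediate
6 | 5-tert-butoxy-2-fluorobenzaldehyde | CC(C)(C)Oc1ccc(F)c(C=O)c1 | intermediate
7 | 4-tert-butoxy-2-(dimethoxymethyl)-1-fluorobenzene | COC(OC)c1cc(OC(C)(C)C)ccc1F | intermediate
8 | [5-tert-butoxy-3-(dimethoxymethyl)-2-fluorophenyl]lithium | COC(OC)c1cc(OC(C)(C)C)cc([Li])c1F | intermediate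
9 | lithium [5-tert-butoxy-3-(dimethoxymethyl)-2-fluorophenyl](dimethylamino)methoxide | COC(OC)c1cc(OC(C)(C)C)cc(C(O[Li])N(C)C)c1F | intermediate
10 | 5-tert-butoxy-3-(dimethoxymethyl)-2-fluorobenzaldehyde | COC(OC)c1cc(OC(C)(C)C)cc(C=O)c1F | intermediate
11 | 5-tert-butoxy-2-fluoroisophthalaldehyde (monomer) | CC(C)(C)Oc1cc(C=O)c(F)c(C=O)c1 | intermediate
12 | 5-tert-butoxy-2-methoxyisophthalaldehyde | CC(C)(C)Oc1cc(C=O)c(OC)c(C=O)c1 | intermediate
13 | 5-hydroxy-2-methoxyisophthalaldehyde (ring F unit) | Oc1cc(C=O)c(OC)c(C=O)c1 | intermediate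
14 | 5-tert-butoxy-2-(3,5-diformyl-4-methoxyphenoxy)isophthalaldehyde (dimer E-F) | CC(C)(C)Oc1cc(C=O)c(Oc2cc(C=O)c(OC)c(C=O)c2)c(C=O)c1 | intermediate
15 | 2-(3,5-diformyl-4-methoxyphenoxy)-5-hydroxyisophthalaldehyde (dimer phenol) | Oc1cc(C=O)c(Oc2cc(C=O)c(OC)c(C=O)c2)c(C=O)c1 | intermediate
16 | trimer D-E-F hexaaldehyde, tert-butyl ether on ring D | CC(C)(C)Oc1cc(C=O)c(Oc2cc(C=O)c(Oc3cc(C=O)c(OC)c(C=O)c3)c(C=O)c2)c(C=O)c1 | intermediate
17 | trimer D-E-F hexaaldehyde, free OH on ring D | Oc1cc(C=O)c(Oc2cc(C=O)c(Oc3cc(C=O)c(OC)c(C=O)c3)c(C=O)c2)c(C=O)c1 | intermediate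
18 | tetramer C-D-E-F octaaldehyde, tert-butyl ether on ring C | CC(C)(C)Oc1cc(C=O)c(Oc2cc(C=O)c(Oc3cc(C=O)c(Oc4cc(C=O)c(OC)c(C=O)c4)c(C=O)c3)c(C=O)c2)c(C=O)c1 | intermediate
19 | tetramer C-D-E-F octaaldehyde, free OH on ring C | Oc1cc(C=O)c(Oc2cc(C=O)c(Oc3cc(C=O)c(Oc4cc(C=O)c(OC)c(C=O)c4)c(C=O)c3)c(C=O)c2)c(C=O)c1 | intermediate
20 | pentamer B-C-D-E-F decaaldehyde, tert-butyl ether on ring B | CC(C)(C)Oc1cc(C=O)c(Oc2cc(C=O)c(Oc3cc(C=O)c(Oc4cc(C=O)c(Oc5cc(C=O)c(OC)c(C=O)c5)c(C=O)c4)c(C=O)c3)c(C=O)c2)c(C=O)c1 | intermediate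
21 | pentamer B-C-D-E-F decaaldehyde, free OH on ring B | Oc1cc(C=O)c(Oc2cc(C=O)c(Oc3cc(C=O)c(Oc4cc(C=O)c(Oc5cc(C=O)c(OC)c(C=O)c5)c(C=O)c4)c(C=O)c3)c(C=O)c2)c(C=O)c1 | intermediate
22 | hexameric dodecaaldehyde (ring A 4-O-tert-butyl, ring F 4-O-methyl) | CC(C)(C)Oc1cc(C=O)c(Oc2cc(C=O)c(Oc3cc(C=O)c(Oc4cc(C=O)c(Oc5cc(C=O)c(Oc6cc(C=O)c(OC)c(C=O)c6)c(C=O)c5)c(C=O)c4)c(C=O)c3)c(C=O)c2)c(C=O)c1 | intermediate
23 | hexameric dodecaformate (same end caps) | CC(C)(C)Oc1cc(OC=O)c(Oc2cc(OC=O)c(Oc3cc(OC=O)c(Oc4cc(OC=O)c(Oc5cc(OC=O)c(Oc6cc(OC=O)c(OC)c(OC=O)c6)c(OC=O)c5)c(OC=O)c4)c(OC=O)c3)c(OC=O)c2)c(OC=O)c1 | intermediate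
24 | hexameric dodecaphenol (same end caps) | CC(C)(C)Oc1cc(O)c(Oc2cc(O)c(Oc3cc(O)c(Oc4cc(O)c(Oc5cc(O)c(Oc6cc(O)c(OC)c(O)c6)c(O)c5)c(O)c4)c(O)c3)c(O)c2)c(O)c1 | intermediate
25 | CNP0187343.0 | Oc1cc(O)c(Oc2cc(O)c(Oc3cc(O)c(Oc4cc(O)c(Oc5cc(O)c(Oc6cc(O)c(O)c(O)c6)c(O)c5)c(O)c4)c(O)c3)c(O)c2)c(O)c1 | target

**Step count and risks**

Total step count: 18. Longest linear sequence: 18 (the route is linear from 1; monomer 11 re-enters as coupling partner in steps 7, 9, 11, 13 and 15).

Steps most likely to fail:

1. Step 16. Hydride migration (giving carboxylic acids) or stalled conversion may occur at some of the twelve sites. The ether oxygen ortho to each formyl group is flanked on both sides and twisted, which weakens its donation, and each formyl group has a meta acceptor. Partial hydrolysis of formates could also expose phenols to the oxidant. Fallback, setting out from 22: the formyl groups would be turned into acetyl groups, for which no hydride shift exists. MeMgBr (THF, −78 °C) would give the dodeca(1-hydroxyethyl) hexamer F1 as a diastereomer mixture. Dess-Martin periodinane would give the dodecaacetyl hexamer F2. Baeyer-Villiger oxidation with CF3CO3H/Na2HPO4 in CH2Cl2, where aryl migrates in preference to methyl, would give the dodecaacetate hexamer F3. Methanolysis (K2CO3, degassed MeOH) comes back to the route at 24.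

2. Step 15 (and, to a lesser degree, step 13). The long-chain phenoxide may attack internal ether carbons that are themselves flanked by two formyl groups, exchanging aryloxide and scrambling chain length, especially if low solubility forces long reaction times. Fallback, setting out from 21: the internal ethers would be deactivated before coupling. HC(OMe)3/PPTS/MeOH would convert all ten formyl groups into dimethyl acetals, giving the deca-acetal pentamer phenol F4. SNAr with 11 (K2CO3, DMF) would give the hexamer F5, in which only ring A carries free formyl groups. Dilute HCl in THF would hydrolyse the acetals and come back to the route at 22.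

3. Step 18. Ether cleavage may be incomplete on a poorly soluble borate network, and the free polyphenol may degrade oxidatively during the Lewis-acid treatment and work-up. Fallback, setting out from 22: the two alkyl ethers would be exchanged at the robust aldehyde stage. BCl3 (CH2Cl2, −78 to 0 °C) cleaves the chelated ring F methoxy group and the tert-butyl ether to give the diphenol dodecaaldehyde F6. BnBr/K2CO3 (DMF, rt) would give the dibenzyl dodecaaldehyde F7. mCPBA would give the dibenzyl dodecaformate F8. KHCO3/MeOH would give the dibenzyl dodecaphenol F9. Neutral hydrogenolysis (H2, palladium on carbon, Pd/C, MeOH/EtOAc) then arrives at the target 25.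

**Further compounds**

F1 | step 16 | dodeca(1-hydroxyethyl) hexamer (end caps as in 22) | CC(C)(C)Oc1cc(C(C)O)c(Oc2cc(C(C)O)c(Oc3cc(C(C)O)c(Oc4cc(C(C)O)c(Oc5cc(C(C)O)c(Oc6cc(C(C)O)c(OC)c(C(C)O)c6)c(C(C)O)c5)c(C(C)O)c4)c(C(C)O)c3)c(C(C)O)c2)c(C(C)O)c1
F2 | step 16 | dodecaacetyl hexamer (end caps as in 22) | CC(C)(C)Oc1cc(C(C)=O)c(Oc2cc(C(C)=O)c(Oc3cc(C(C)=O)c(Oc4cc(C(C)=O)c(Oc5cc(C(C)=O)c(Oc6cc(C(C)=O)c(OC)c(C(C)=O)c6)c(C(C)=O)c5)c(C(C)=O)c4)c(C(C)=O)c3)c(C(C)=O)c2)c(C(C)=O)c1
F3 | step 16 | dodecaacetate hexamer (end caps as in 22) | CC(C)(C)Oc1cc(OC(C)=O)c(Oc2cc(OC(C)=O)c(Oc3cc(OC(C)=O)c(Oc4cc(OC(C)=O)c(Oc5cc(OC(C)=O)c(Oc6cc(OC(C)=O)c(OC)c(OC(C)=O)c6)c(OC(C)=O)c5)c(OC(C)=O)c4)c(OC(C)=O)c3)c(OC(C)=O)c2)c(OC(C)=O)c1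
F4 | step 15 | pentamer phenol deca(dimethyl acetal) | Oc1cc(C(OC)OC)c(Oc2cc(C(OC)OC)c(Oc3cc(C(OC)OC)c(Oc4cc(C(OC)OC)c(Oc5cc(C(OC)OC)c(OC)c(C(OC)OC)c5)c(C(OC)OC)c4)c(C(OC)OC)c3)c(C(OC)OC)c2)c(C(OC)OC)c1
F5 | step 15 | hexamer with free formyl groups on ring A and dimethyl acetals on rings B to F | CC(C)(C)Oc1cc(C=O)c(Oc2cc(C(OC)OC)c(Oc3cc(C(OC)OC)c(Oc4cc(C(OC)OC)c(Oc5cc(C(OC)OC)c(Oc6cc(C(OC)OC)c(OC)c(C(OC)OC)c6)c(C(OC)OC)c5)c(C(OC)OC)c4)c(C(OC)OC)c3)c(C(OC)OC)c2)c(C=O)c1
F6 | step 18 | diphenol dodecaaldehyde hexamer (ring A 4-OH, ring F 4-OH) | Oc1cc(C=O)c(Oc2cc(C=O)c(Oc3cc(C=O)c(Oc4cc(C=O)c(Oc5cc(C=O)c(Oc6cc(C=O)c(O)c(C=O)c6)c(C=O)c5)c(C=O)c4)c(C=O)c3)c(C=O)c2)c(C=O)c1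
F7 | step 18 | dibenzyl dodecaaldehyde hexamer | C(c1ccccc1)Oc2cc(C=O)c(Oc3cc(C=O)c(Oc4cc(C=O)c(Oc5cc(C=O)c(Oc6cc(C=O)c(Oc7cc(C=O)c(OCc8ccccc8)c(C=O)c7)c(C=O)c6)c(C=O)c5)c(C=O)c4)c(C=O)c3)c(C=O)c2
F8 | step 18 | dibenzyl dodecaformate hexamer | C(c1ccccc1)Oc2cc(OC=O)c(Oc3cc(OC=O)c(Oc4cc(OC=O)c(Oc5cc(OC=O)c(Oc6cc(OC=O)c(Oc7cc(OC=O)c(OCc8ccccc8)c(OC=O)c7)c(OC=O)c6)c(OC=O)c5)c(OC=O)c4)c(OC=O)c3)c(OC=O)c2
F9 | step 18 | dibenzyl dodecaphenol hexamer | C(c1ccccc1)Oc2cc(O)c(Oc3cc(O)c(Oc4cc(O)c(Oc5cc(O)c(Oc6cc(O)c(Oc7cc(O)c(OCc8ccccc8)c(O)c7)c(O)c6)c(O)c5)c(O)c4)c(O)c3)c(O)c2
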